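The route rests on cutting ring C, the dihydrobenzofuran carrying the 3,5-dihydroxyphenyl group at C3, at O1–C2 and C2–C3. Because C2 is bonded to both O1 and C3, one benzylic ylide carbon can bridge the oxygen and the exocyclic carbon of an ortho-quinone methide. A single operation thus forms both bonds, closes ring C and sets the trans C2/C3 pair in absolute sense through a C2-symmetric thiolane. The precursor is the 2-[aryl(tosyl)methyl]phenol 6, which releases the quinone methide with base, partnered with the chiral 4-methoxybenzylthiolanium salt 11. The same annulation with the antipodal salt later builds ring B, and dehydrogenation of the annulation product supplies ring A.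

Key step: step 8

Remarks
- Ring A is the benzofuran. Ring B is the central dihydrobenzofuran, bonded through C5 to the alkene and through C3 to C4 of ring C. Ring C is the terminal dihydrobenzofuran. The target SMILES corresponds to ring B (2R,3R), ring C (2S,3S), both trans, and an E alkene.
- Assumption on the sense of induction: the accepted ylide model for this thiolane (aryl group turned away from the ring, attack on the face remote from the methyl group cis to the ylide carbon) accounts for the (S,S)-stilbene oxides that the (2R,5R)-sulfide is known to give with aldehydes. Carried over to the annulation, where aryl outranks C3 at C2, it predicts (2R,3R) from the (2R,5R)-salt and (2S,3S) from the (2S,5S)-salt. Ring C is therefore made with the (2S,5S)-salt 11 and ring B with the (2R,5R)-salt 21; should the sense prove opposite, the two salts exchange roles.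

Step 1
Reactants: 1 1-bromo-3,5-dimethoxybenzene
Product: 2 2-bromo-4,6-dimethoxybenzaldehyde
Conditions: POCl3, DMF, 0 °C → 100 °C; aq NaOAc
Reagents that add atoms: N,N-dimethylformamide CN(C)C=O; water O
Why: Vilsmeier–Haack formylation, in which the chloroiminium ion attacks the position para to one methoxy group and ortho to the other (next to bromine), the known preferred site of this arene over the more crowded position between the two methoxy groups.

Step 2
Reactants: 2 2-bromo-4,6-dimethoxybenzaldehyde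
Product: 3 2-bromo-6-hydroxy-4-methoxybenzaldehyde
Conditions: BCl3 (1 M in CH2Cl2), CH2Cl2, −78 °C → rt; H2O
Reagents that add atoms: none
Why: Chelation-controlled Lewis acid ether cleavage, in which BCl3 is held between the aldehyde oxygen and the neighbouring methoxy oxygen so that only the ortho methyl ether is cleaved.

Step 3
Reactants: 3 2-bromo-6-hydroxy-4-methoxybenzaldehyde; 1 1-bromo-3,5-dimethoxybenzene
Product: 5 3-bromo-2-[(3,5-dimethoxyphenyl)(hydroxy)methyl]-5-methoxyphenol (racemic), via arylmagnesium bromide 4 (not isolated)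
Conditions: 1 (2.3 equiv), Mg, I2 (cat.), THF, reflux; then 3, THF, 0 °C → rt; aq NH4Cl
Reagents that add atoms: none
Why: Grignard addition, in which the first equivalent of 4 deprotonates the phenol and the second adds to the magnesium-chelated aldehyde, the new carbinol centre being racemic and irrelevant because it becomes planar in step 8.

Step 4
Reactants: 5 3-bromo-2-[(3,5-dimethoxyphenyl)(hydroxy)methyl]-5-methoxyphenol
Product: 6 3-bromo-2-[(3,5-dimethoxyphenyl)(4-methylphenylsulfonyl)methyl]-5-methoxyphenol (racemic)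
Conditions: p-TolSO2H (1.5 equiv), TsOH·H2O (10 mol %), CH2Cl2, rt
Reagents that add atoms: p-toluenesulfinic acid Cc1ccc(cc1)S(=O)O
Why: Acid-promoted SN1 hydroxyl-to-sulfinate exchange, in which the carbinol ionises to a cation stabilised by the ortho-hydroxyl and para-methoxy groups and is captured at sulfur, the standard entry to 2-(sulfonylalkyl)phenols.

Step 5
Reactants: 7 (2R,5R)-hexane-2,5-diol
Product: 8 (2R,5R)-hexane-2,5-diyl dimethanesulfonate
Conditions: MsCl, Et3N, CH2Cl2, 0 °C
Reagents that add atoms: methanesulfonyl chloride CS(=O)(=O)Cl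
Why: O-Sulfonylation (mesylation) of both secondary alcohols takes place at oxygen, so both stereocentres are retained.

Step 6
Reactants: 8 (2R,5R)-hexane-2,5-diyl dimethanesulfonate
Product: 9 (2S,5S)-2,5-dimethylthiolane
Conditions: Na2S·9H2O, DMSO, rt; distillation
Reagents that add atoms: sodium sulfide [Na+].[Na+].[S-2]
Why: Double SN2 thioetherification, in which sulfide displaces one mesylate and the resulting thiolate closes the ring on the other, each with inversion, so that the (2R,5R)-dimesylate gives the (2S,5S)-thiolane.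

Step 7
Reactants: 9 (2S,5S)-2,5-dimethylthiolane; 10 4-methoxybenzyl bromide
Product: 11 (2S,5S)-1-[(4-methoxyphenyl)methyl]-2,5-dimethylthiolan-1-ium bromide
Conditions: acetone, rt, dark; precipitate washed with Et2O
Reagents that add atoms: none
Why: SN2 S-alkylation of the sulfide by the reactive benzylic bromide gives a crystalline sulfonium salt, a single one because the C2 axis makes both faces of sulfur equivalent.

Step 8
Reactants: 6 3-bromo-2-[(3,5-dimethoxyphenyl)(4-methylphenylsulfonyl)methyl]-5-methoxyphenol; 11 (2S,5S)-1-[(4-methoxyphenyl)methyl]-2,5-dimethylthiolan-1-ium bromide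
Product: 15 (2S,3S)-4-bromo-3-(3,5-dimethoxyphenyl)-6-methoxy-2-(4-methoxyphenyl)-2,3-dihydro-1-benzofuran, via ortho-quinone methide 12 (not isolated), via sulfonium ylide 13 (not isolated), via phenoxide betaine 14 (not isolated)
Conditions: 11 (1.5 equiv), Cs2CO3 (3 equiv), MeCN, 0 °C → rt
Reagents that add atoms: none
Why: Cs2CO3 deprotonates the phenol of 6, sulfinate leaves to give quinone methide 12, and the same base forms ylide 13 from 11; the ylide carbon adds to the exocyclic carbon of 12 (C2–C3), the ring re-aromatises to phenoxide betaine 14, and the phenoxide displaces the thiolane (O1–C2). The closest known reaction type is the [4+1] annulation of ortho-quinone methides, released from 2-(sulfonylalkyl)phenols, with sulfonium ylides, here joined to chiral-sulfide control as in asymmetric ylide epoxidation. Ring C closes in a 5-exo-tet substitution with inversion at the ylide carbon. The trans C2/C3 relation follows from closure of the betaine whose anti-periplanar O–C–S conformer keeps the two aryl groups apart, betaine formation being reversible for a semi-stabilised ylide; the absolute configuration comes from the C2-symmetric thiolane, in which the aryl group of the ylide turns away from the ring and the methyl group cis to the ylide carbon blocks one face. The step needs C–C bond formation at the exocyclic carbon in preference to O- or S-benzylation by 11: re-aromatisation drives the 1,4-addition, unimolecular loss of sulfinate keeps the phenoxide concentration low, and the excess of 11 covers what sulfinate consumes. The bromide at C4 is inert to these conditions and is kept for steps 9 and 15.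

Step 9
Reactants: 15 (2S,3S)-4-bromo-3-(3,5-dimethoxyphenyl)-6-methoxy-2-(4-methoxyphenyl)-2,3-dihydro-1-benzofuran (a portion; mixed or stereochemically impure fractions serve equally)
Product: 16 4-bromo-3-(3,5-dimethoxyphenyl)-6-methoxy-2-(4-methoxyphenyl)-1-benzofuran
Conditions: DDQ (1.5 equiv), anhydrous PhMe, 80 °C
Reagents that add atoms: none
Why: DDQ dehydrogenation, in which hydride is abstracted from C2 (benzylic, next to oxygen and to a 4-methoxyphenyl group) and the C3 proton is then lost, aromatises the furan ring and erases both stereocentres.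

Step 10
Reactants: 16 4-bromo-3-(3,5-dimethoxyphenyl)-6-methoxy-2-(4-methoxyphenyl)-1-benzofuran
Product: 17 3-(3,5-dimethoxyphenyl)-4-ethenyl-6-methoxy-2-(4-methoxyphenyl)-1-benzofuran
Conditions: vinylboronic acid pinacol ester, Pd(OAc)2 (5 mol %), SPhos (10 mol %), K3PO4, 1,4-dioxane/H2O, 90 °C
Reagents that add atoms: 2-ethenyl-4,4,5,5-tetramethyl-1,3,2-dioxaborolane C=CB1OC(C)(C)C(C)(C)O1
Why: Suzuki–Miyaura coupling, in which the bulky biaryl phosphine lets zerovalent palladium insert into the hindered C4–Br bond before transmetalation of the vinyl boronate and reductive elimination.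

Step 11
Reactants: 18 (2S,5S)-hexane-2,5-diol
Product: 19 (2S,5S)-hexane-2,5-diyl dimethanesulfonate
Conditions: MsCl, Et3N, CH2Cl2, 0 °C
Reagents that add atoms: methanesulfonyl chloride CS(=O)(=O)Cl
Why: O-Sulfonylation (mesylation) as in step 5, with retention at both stereocentres.

Step 12
Reactants: 19 (2S,5S)-hexane-2,5-diyl dimethanesulfonate
Product: 20 (2R,5R)-2,5-dimethylthiolane
Conditions: Na2S·9H2O, DMSO, rt; distillation
Reagents that add atoms: sodium sulfide [Na+].[Na+].[S-2]
Why: Double SN2 thioetherification as in step 6, with inversion at both centres giving the (2R,5R)-thiolane.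

Step 13
Reactants: 20 (2R,5R)-2,5-dimethylthiolane; 10 4-methoxybenzyl bromide
Product: 21 (2R,5R)-1-[(4-methoxyphenyl)methyl]-2,5-dimethylthiolan-1-ium bromide
Conditions: acetone, rt, dark; precipitate washed with Et2O
Reagents that add atoms: none
Why: SN2 S-alkylation as in step 7 gives the antipodal salt needed for ring B.

Step 14
Reactants: 22 5-bromo-2-hydroxybenzaldehyde
Product: 23 4-bromo-2-formylphenyl tert-butyl carbonate
Conditions: Boc2O, i-Pr2NEt, DMAP (cat.), CH2Cl2, 0 °C → rt
Reagents that add atoms: di-tert-butyl dicarbonate CC(C)(C)OC(=O)OC(=O)OC(C)(C)C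
Why: DMAP-catalysed O-acylation of the phenol gives the aryl carbonate, which serves in step 15 as the internal source of the benzylic leaving group.

Step 15
Reactants: 15 (2S,3S)-4-bromo-3-(3,5-dimethoxyphenyl)-6-methoxy-2-(4-methoxyphenyl)-2,3-dihydro-1-benzofuran; 23 4-bromo-2-formylphenyl tert-butyl carbonate
Product: 26 tert-butyl {(5-bromo-2-hydroxyphenyl)[(2S,3S)-3-(3,5-dimethoxyphenyl)-6-methoxy-2-(4-methoxyphenyl)-2,3-dihydro-1-benzofuran-4-yl]methyl} carbonate (epimer mixture at the carbinol carbon), via aryllithium 24 (not isolated), via lithium alkoxide 25 (not isolated)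
Conditions: n-BuLi, THF, −78 °C; then 23 (1.2 equiv), −78 °C; AcOH, −78 °C; extractive work-up, crude used at once
Reagents that add atoms: none
Why: Bromine–lithium exchange and 1,2-addition of aryllithium 24 to the aldehyde give alkoxide 25, which takes over the neighbouring tert-butoxycarbonyl group through a six-membered transition state (anionic O-to-O acyl transfer), so the phenol is unveiled and the benzylic leaving group installed without acid, which would expose the derived cation to Friedel–Crafts capture by the adjacent 3,5-dimethoxyphenyl ring; the carbinol epimers converge in step 16.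

Step 16
Reactants: 26 tert-butyl {(5-bromo-2-hydroxyphenyl)[(2S,3S)-3-(3,5-dimethoxyphenyl)-6-methoxy-2-(4-methoxyphenyl)-2,3-dihydro-1-benzofuran-4-yl]methyl} carbonate; 21 (2R,5R)-1-[(4-methoxyphenyl)methyl]-2,5-dimethylthiolan-1-ium bromide
Product: 30 (2R,3R)-5-bromo-3-[(2S,3S)-3-(3,5-dimethoxyphenyl)-6-methoxy-2-(4-methoxyphenyl)-2,3-dihydro-1-benzofuran-4-yl]-2-(4-methoxyphenyl)-2,3-dihydro-1-benzofuran, via ortho-quinone methide 27 (not isolated), via sulfonium ylide 28 (not isolated), via phenoxide betaine 29 (not isolated)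
Conditions: 21 (1.5 equiv), Cs2CO3 (3 equiv), MeCN, 0 °C → rt
Reagents that add atoms: none
Why: The [4+1] sulfonium ylide annulation of step 8 is repeated, the phenoxide of 26 expelling tert-butyl carbonate to give quinone methide 27, which takes up ylide 28 at its exocyclic carbon (C2–C3 of ring B) before betaine 29 closes O1–C2 in a 5-exo-tet displacement with inversion, the trans pair following from the anti betaine and the (2R,3R) sense from the (2R,5R)-thiolane, which is expected to override the bias of the remote ring C stereocentres.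

Step 17
Reactants: 30 (2R,3R)-5-bromo-3-[(2S,3S)-3-(3,5-dimethoxyphenyl)-6-methoxy-2-(4-methoxyphenyl)-2,3-dihydro-1-benzofuran-4-yl]-2-(4-methoxyphenyl)-2,3-dihydro-1-benzofuran; 17 3-(3,5-dimethoxyphenyl)-4-ethenyl-6-methoxy-2-(4-methoxyphenyl)-1-benzofuran
Product: 31 (2R,3R)-3-[(2S,3S)-3-(3,5-dimethoxyphenyl)-6-methoxy-2-(4-methoxyphenyl)-2,3-dihydro-1-benzofuran-4-yl]-5-{(E)-2-[3-(3,5-dimethoxyphenyl)-6-methoxy-2-(4-methoxyphenyl)-1-benzofuran-4-yl]ethenyl}-2-(4-methoxyphenyl)-2,3-dihydro-1-benzofuran (nona-O-methyl ether of the target)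
Conditions: Pd2(dba)3 (2.5 mol %), P(t-Bu)3·HBF4 (10 mol %), Cy2NMe, 1,4-dioxane, 90 °C
Reagents that add atoms: none
Why: Mizoroki–Heck reaction, in which the arylpalladium species from 30 adds to the unsubstituted alkene carbon of 17 and syn beta-hydride elimination from the less crowded rotamer gives the E-stilbene, the amine base being too weak to touch the benzylic stereocentres.

Step 18
Reactants: 31 nona-O-methyl ether of the target
Product: 32 CNP0135983.1, 5-[(2S,3S)-4-[(2R,3R)-5-{(E)-2-[3-(3,5-dihydroxyphenyl)-6-hydroxy-2-(4-hydroxyphenyl)-1-benzofuran-4-yl]ethenyl}-2-(4-hydroxyphenyl)-2,3-dihydro-1-benzofuran-3-yl]-6-hydroxy-2-(4-hydroxyphenyl)-2,3-dihydro-1-benzofuran-3-yl]benzene-1,3-diol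
Conditions: BBr3 (1 M in CH2Cl2, excess), CH2Cl2, −78 °C → rt; MeOH, then H2O
Reagents that add atoms: none
Why: Lewis acid ether cleavage with BBr3 removes all nine aryl methyl groups, and any transient C2–O ionisation in ring B or ring C should reclose to the more stable trans isomer fixed by the unchanged C3 centre, so the four stereocentres are retained.

Compound list
1 | 1-bromo-3,5-dimethoxybenzene | COc1cc(Br)cc(OC)c1 | starting material
2 | 2-bromo-4,6-dimethoxybenzaldehyde | COc1cc(Br)c(C=O)c(OC)c1 | intermediate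
3 | 2-bromo-6-hydroxy-4-methoxybenzaldehyde | COc1cc(O)c(C=O)c(Br)c1 | intermediate
4 | (3,5-dimethoxyphenyl)magnesium bromide | COc1cc([Mg]Br)cc(OC)c1 | intermediate (not isolated)
5 | 3-bromo-2-[(3,5-dimethoxyphenyl)(hydroxy)methyl]-5-methoxyphenol (racemic) | COc1cc(O)c(C(O)c2cc(OC)cc(OC)c2)c(Br)c1 | intermediate
6 | 3-bromo-2-[(3,5-dimethoxyphenyl)(4-methylphenylsulfonyl)methyl]-5-methoxyphenol (racemic) | COc1cc(O)c(C(c2cc(OC)cc(OC)c2)S(=O)(=O)c2ccc(C)cc2)c(Br)c1 | intermediate
7 | (2R,5R)-hexane-2,5-diol | C[C@@H](O)CC[C@@H](C)O | starting material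
8 | (2R,5R)-hexane-2,5-diyl dimethanesulfonate | C[C@@H](OS(C)(=O)=O)CC[C@@H](C)OS(C)(=O)=O | intermediate
9 | (2S,5S)-2,5-dimethylthiolane | S1[C@@H](C)CC[C@@H]1C | intermediate
10 | 4-methoxybenzyl bromide | COc1ccc(CBr)cc1 | starting material
11 | (2S,5S)-1-[(4-methoxyphenyl)methyl]-2,5-dimethylthiolan-1-ium bromide | COc1ccc(C[S+]2[C@@H](C)CC[C@@H]2C)cc1.[Br-] | intermediate
12 | 5-bromo-6-[(3,5-dimethoxyphenyl)methylidene]-3-methoxycyclohexa-2,4-dien-1-one (ortho-quinone methide) | COC1=CC(=O)C(=Cc2cc(OC)cc(OC)c2)C(Br)=C1 | intermediate (not isolated)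
13 | [(2S,5S)-2,5-dimethylthiolan-1-ium-1-yl](4-methoxyphenyl)methanide (sulfonium ylide) | COc1ccc([CH-][S+]2[C@@H](C)CC[C@@H]2C)cc1 | intermediate (not isolated)
14 | 3-bromo-2-[(1S,2R)-1-(3,5-dimethoxyphenyl)-2-[(2S,5S)-2,5-dimethylthiolan-1-ium-1-yl]-2-(4-methoxyphenyl)ethyl]-5-methoxyphenolate (betaine) | [O-]c1cc(OC)cc(Br)c1[C@H](c1cc(OC)cc(OC)c1)[C@H](c1ccc(OC)cc1)[S+]1[C@@H](C)CC[C@@H]1C | intermediate (not isolated)
15 | (2S,3S)-4-bromo-3-(3,5-dimethoxyphenyl)-6-methoxy-2-(4-methoxyphenyl)-2,3-dihydro-1-benzofuran | Brc1cc(OC)cc2c1[C@H](c1cc(OC)cc(OC)c1)[C@@H](c1ccc(OC)cc1)O2 | intermediate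
16 | 4-bromo-3-(3,5-dimethoxyphenyl)-6-methoxy-2-(4-methoxyphenyl)-1-benzofuran | COc1cc(Br)c2c(c1)oc(-c1ccc(OC)cc1)c2-c1cc(OC)cc(OC)c1 | intermediate
17 | 3-(3,5-dimethoxyphenyl)-4-ethenyl-6-methoxy-2-(4-methoxyphenyl)-1-benzofuran | COc1cc(C=C)c2c(c1)oc(-c1ccc(OC)cc1)c2-c1cc(OC)cc(OC)c1 | intermediate
18 | (2S,5S)-hexane-2,5-diol | C[C@H](O)CC[C@H](C)O | starting material
19 | (2S,5S)-hexane-2,5-diyl dimethanesulfonate | C[C@H](OS(C)(=O)=O)CC[C@H](C)OS(C)(=O)=O | intermediate
20 | (2R,5R)-2,5-dimethylthiolane | S1[C@H](C)CC[C@H]1C | intermediate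
21 | (2R,5R)-1-[(4-methoxyphenyl)methyl]-2,5-dimethylthiolan-1-ium bromide | COc1ccc(C[S+]2[C@H](C)CC[C@H]2C)cc1.[Br-] | intermediate
22 | 5-bromo-2-hydroxybenzaldehyde | O=Cc1cc(Br)ccc1O | starting material
23 | 4-bromo-2-formylphenyl tert-butyl carbonate | O=Cc1cc(Br)ccc1OC(=O)OC(C)(C)C | intermediate
24 | [(2S,3S)-3-(3,5-dimethoxyphenyl)-6-methoxy-2-(4-methoxyphenyl)-2,3-dihydro-1-benzofuran-4-yl]lithium | [Li]c1cc(OC)cc2c1[C@H](c1cc(OC)cc(OC)c1)[C@@H](c1ccc(OC)cc1)O2 | intermediate (not isolated)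
25 | lithium {5-bromo-2-[(tert-butoxycarbonyl)oxy]phenyl}[(2S,3S)-3-(3,5-dimethoxyphenyl)-6-methoxy-2-(4-methoxyphenyl)-2,3-dihydro-1-benzofuran-4-yl]methanolate (epimer mixture) | [Li+].[O-]C(c1cc(Br)ccc1OC(=O)OC(C)(C)C)c1cc(OC)cc2c1[C@H](c1cc(OC)cc(OC)c1)[C@@H](c1ccc(OC)cc1)O2 | intermediate (not isolated)
26 | tert-butyl {(5-bromo-2-hydroxyphenyl)[(2S,3S)-3-(3,5-dimethoxyphenyl)-6-methoxy-2-(4-methoxyphenyl)-2,3-dihydro-1-benzofuran-4-yl]methyl} carbonate (epimer mixture) | CC(C)(C)OC(=O)OC(c1cc(Br)ccc1O)c1cc(OC)cc2c1[C@H](c1cc(OC)cc(OC)c1)[C@@H](c1ccc(OC)cc1)O2 | intermediate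
27 | 4-bromo-6-{[(2S,3S)-3-(3,5-dimethoxyphenyl)-6-methoxy-2-(4-methoxyphenyl)-2,3-dihydro-1-benzofuran-4-yl]methylidene}cyclohexa-2,4-dien-1-one (ortho-quinone methide) | O=C1C=CC(Br)=CC1=Cc1cc(OC)cc2c1[C@H](c1cc(OC)cc(OC)c1)[C@@H](c1ccc(OC)cc1)O2 | intermediate (not isolated)
28 | [(2R,5R)-2,5-dimethylthiolan-1-ium-1-yl](4-methoxyphenyl)methanide (sulfonium ylide) | COc1ccc([CH-][S+]2[C@H](C)CC[C@H]2C)cc1 | intermediate (not isolated)
29 | 4-bromo-2-[(1R,2S)-1-[(2S,3S)-3-(3,5-dimethoxyphenyl)-6-methoxy-2-(4-methoxyphenyl)-2,3-dihydro-1-benzofuran-4-yl]-2-[(2R,5R)-2,5-dimethylthiolan-1-ium-1-yl]-2-(4-methoxyphenyl)ethyl]phenolate (betaine) | [O-]c1ccc(Br)cc1[C@@H](c1cc(OC)cc2c1[C@H](c1cc(OC)cc(OC)c1)[C@@H](c1ccc(OC)cc1)O2)[C@@H](c1ccc(OC)cc1)[S+]1[C@H](C)CC[C@H]1C | intermediate (not isolated)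
30 | (2R,3R)-5-bromo-3-[(2S,3S)-3-(3,5-dimethoxyphenyl)-6-methoxy-2-(4-methoxyphenyl)-2,3-dihydro-1-benzofuran-4-yl]-2-(4-methoxyphenyl)-2,3-dihydro-1-benzofuran | Brc1ccc2c(c1)[C@@H](c1cc(OC)cc3c1[C@H](c1cc(OC)cc(OC)c1)[C@@H](c1ccc(OC)cc1)O3)[C@H](c1ccc(OC)cc1)O2 | intermediate
31 | nona-O-methyl ether of the target (full name in step 17) | COc1ccc(-c2oc3cc(OC)cc(/C=C/c4ccc5c(c4)[C@@H](c4cc(OC)cc6c4[C@H](c4cc(OC)cc(OC)c4)[C@@H](c4ccc(OC)cc4)O6)[C@H](c4ccc(OC)cc4)O5)c3c2-c2cc(OC)cc(OC)c2)cc1 | intermediate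
32 | CNP0135983.1 (full name in step 18) | Oc1ccc(-c2oc3cc(O)cc(/C=C/c4ccc5c(c4)[C@@H](c4cc(O)cc6c4[C@H](c4cc(O)cc(O)c4)[C@@H](c4ccc(O)cc4)O6)[C@H](c4ccc(O)cc4)O5)c3c2-c2cc(O)cc(O)c2)cc1 | target

Total step count: 18. Longest linear sequence: 9 steps (steps 1, 2, 3, 4, 8, 15, 16, 17, 18, from 1 to 32).

Steps most likely to fail

Step 8. The thiolane ylide may discriminate poorly between the faces of a crowded quinone methide, and benzyl transfer from the sulfonium salt to phenoxide or sulfinate may compete with ylide addition. The fallback sets out from 6 and comes back at 15. Tetrahydrothiophene is alkylated with 10 to give the achiral salt 1-[(4-methoxyphenyl)methyl]thiolan-1-ium bromide F1. With 6 and Cs2CO3 in MeCN, its less hindered ylide should give the racemic trans-dihydrobenzofuran F2 by the same annulation. Preparative chromatography on a chiral stationary phase then separates 15 from its (2R,3R)-antipode F3. F3 is not lost, because DDQ converts it into 16.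

Step 16. The ring C stereocentres may oppose the thiolane (mismatched double stereodifferentiation), or carbonate may be lost from 26 before the ylide is present; either would erode the diastereomer ratio or the mass balance. The fallback sets out from 15 and comes back at 30, bypassing steps 14 to 16 through a rhodium carbene C–H insertion.
- 22 is O-alkylated with 10 (K2CO3, DMF) to give 5-bromo-2-[(4-methoxyphenyl)methoxy]benzaldehyde F4.
- Aryllithium 24 (from 15 and n-BuLi, THF, −78 °C) adds to F4 to give the diarylmethanol F5.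
- Dess–Martin periodinane oxidises F5 to the diaryl ketone F6.
- Hydrazine hydrate (EtOH, AcOH, reflux) converts F6 into the hydrazone F7.
- MnO2 oxidises F7 to the diaryldiazomethane F8.
- With Rh2(S-PTAD)4 or its enantiomer, chosen to set 3R, F8 loses dinitrogen and the donor/donor carbene inserts into the benzylic ether C–H bond, giving the cis-(2S,3R) dihydrobenzofuran F9.
- TFA in CH2Cl2 epimerises C2 of F9 through the 4-methoxybenzylic cation to the trans isomer 30.

Step 18. Ninefold ether cleavage exposes the stilbene and both benzylic C2–O bonds to strong acid. Protonation of the alkene followed by Friedel–Crafts closure onto a neighbouring resorcinol ring, or incomplete cleavage, may result. The fallback sets out from 30 and 16 and comes back at 32; it removes the methyl groups before the acid-sensitive stilbene exists. BBr3 converts 30 into the pentaphenol bromide F10 and 16 into the tetraphenol bromide F11. Suzuki–Miyaura vinylation of F11 (vinylboronic acid pinacol ester, Pd(OAc)2, SPhos, K3PO4, dioxane/H2O) gives the vinyl tetraphenol F12. A Mizoroki–Heck coupling of F10 with F12 (Pd(OAc)2, P(o-tol)3, Et3N, DMF, 100 °C) then gives 32 directly under non-acidic conditions.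

Further compounds
F1 | step 8 | 1-[(4-methoxyphenyl)methyl]thiolan-1-ium bromide | COc1ccc(C[S+]2CCCC2)cc1.[Br-]
F2 | step 8 | racemic trans-4-bromo-3-(3,5-dimethoxyphenyl)-6-methoxy-2-(4-methoxyphenyl)-2,3-dihydro-1-benzofuran (1:1 mixture of 15 and F3) | Brc1cc(OC)cc2c1[C@H](c1cc(OC)cc(OC)c1)[C@@H](c1ccc(OC)cc1)O2.Brc1cc(OC)cc2c1[C@@H](c1cc(OC)cc(OC)c1)[C@H](c1ccc(OC)cc1)O2
F3 | step 8 | (2R,3R)-4-bromo-3-(3,5-dimethoxyphenyl)-6-methoxy-2-(4-methoxyphenyl)-2,3-dihydro-1-benzofuran | Brc1cc(OC)cc2c1[C@@H](c1cc(OC)cc(OC)c1)[C@H](c1ccc(OC)cc1)O2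
F4 | step 16 | 5-bromo-2-[(4-methoxyphenyl)methoxy]benzaldehyde | O=Cc1cc(Br)ccc1OCc1ccc(OC)cc1
F5 | step 16 | {5-bromo-2-[(4-methoxyphenyl)methoxy]phenyl}[(2S,3S)-3-(3,5-dimethoxyphenyl)-6-methoxy-2-(4-methoxyphenyl)-2,3-dihydro-1-benzofuran-4-yl]methanol (epimer mixture) | OC(c1cc(Br)ccc1OCc1ccc(OC)cc1)c1cc(OC)cc2c1[C@H](c1cc(OC)cc(OC)c1)[C@@H](c1ccc(OC)cc1)O2
F6 | step 16 | {5-bromo-2-[(4-methoxyphenyl)methoxy]phenyl}[(2S,3S)-3-(3,5-dimethoxyphenyl)-6-methoxy-2-(4-methoxyphenyl)-2,3-dihydro-1-benzofuran-4-yl]methanone | O=C(c1cc(Br)ccc1OCc1ccc(OC)cc1)c1cc(OC)cc2c1[C@H](c1cc(OC)cc(OC)c1)[C@@H](c1ccc(OC)cc1)O2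
F7 | step 16 | hydrazone of F6 (E/Z mixture) | NN=C(c1cc(Br)ccc1OCc1ccc(OC)cc1)c1cc(OC)cc2c1[C@H](c1cc(OC)cc(OC)c1)[C@@H](c1ccc(OC)cc1)O2
F8 | step 16 | (2S,3S)-4-[{5-bromo-2-[(4-methoxyphenyl)methoxy]phenyl}(diazo)methyl]-3-(3,5-dimethoxyphenyl)-6-methoxy-2-(4-methoxyphenyl)-2,3-dihydro-1-benzofuran | [N-]=[N+]=C(c1cc(Br)ccc1OCc1ccc(OC)cc1)c1cc(OC)cc2c1[C@H](c1cc(OC)cc(OC)c1)[C@@H](c1ccc(OC)cc1)O2
F9 | step 16 | (2S,3R)-5-bromo-3-[(2S,3S)-3-(3,5-dimethoxyphenyl)-6-methoxy-2-(4-methoxyphenyl)-2,3-dihydro-1-benzofuran-4-yl]-2-(4-methoxyphenyl)-2,3-dihydro-1-benzofuran (cis in ring B) | Brc1ccc2c(c1)[C@@H](c1cc(OC)cc3c1[C@H](c1cc(OC)cc(OC)c1)[C@@H](c1ccc(OC)cc1)O3)[C@@H](c1ccc(OC)cc1)O2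
F10 | step 18 | 5-[(2S,3S)-4-[(2R,3R)-5-bromo-2-(4-hydroxyphenyl)-2,3-dihydro-1-benzofuran-3-yl]-6-hydroxy-2-(4-hydroxyphenyl)-2,3-dihydro-1-benzofuran-3-yl]benzene-1,3-diol | Brc1ccc2c(c1)[C@@H](c1cc(O)cc3c1[C@H](c1cc(O)cc(O)c1)[C@@H](c1ccc(O)cc1)O3)[C@H](c1ccc(O)cc1)O2
F11 | step 18 | 5-[4-bromo-6-hydroxy-2-(4-hydroxyphenyl)-1-benzofuran-3-yl]benzene-1,3-diol | Oc1cc(Br)c2c(c1)oc(-c1ccc(O)cc1)c2-c1cc(O)cc(O)c1
F12 | step 18 | 5-[4-ethenyl-6-hydroxy-2-(4-hydroxyphenyl)-1-benzofuran-3-yl]benzene-1,3-diol | Oc1cc(C=C)c2c(c1)oc(-c1ccc(O)cc1)c2-c1cc(O)cc(O)c1
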